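**Charge ratio.** If each coupling partner takes up one substrate, a flask can consume a fraction of its substrate equal to the ratio of the charges, coupling partner over substrate, as long as that ratio stays below one. For this flask (the south-west run followed on) that ratio is 0.700.

all flasks: substrate 0.80 M

| flask | coupling partner | temperature | remark | time |
|---|---|---|---|---|
| south-west | 0.56 M | 50 °C | the very flask that is asked about, followed so far |  |
| west | 0.38 M | 35 °C | run made earlier |  |
| flask | 0.560 M | 50 °C |  | 3.0 d |

- south-west (time / h: target / %, substrate / %): 6.00: 38.1, 33.0; 8.00: 39.5, 32.2; 12.0: 40.0, 29.9; 20.0: 40.8, 29.4; 30.0: 40.4, 29.4; 50.0: 40.5, 30.3; 72.0: 41.4, 30.6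
- west (time / h: target / %, substrate / %): 0.667: 2.3, 65.6; 1.00: 2.8, 65.3; 1.33: 2.8, 65.4; 2.00: 4.7, 64.4; 3.00: 4.9, 62.6; 5.00: 6.9, 60.8; 8.00: 8.0, 58.0

(each reading ± 0.5 percentage points)

- larch: at 3.0 d add coupling partner, 50.0% of the amount charged, then wait 40 h
- elm: change nothing and wait 40 h more
- cedar: at 3.0 d take out 90% of the target then present, then wait 40 h
- maple: at 3.0 d raise the temperature by 25 K, then wait 40 h

- target, in percent of the substrate first charged, at 3.0 d
- which option adds most target ("none" when 2 percentage points or less is all one gets) (larch / elm / cedar / maple / none)
- target present, with what was taken out counted in, in percent of the substrate first charged, after larch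
- target present, with what was taken out counted in, in percent of the substrate first charged, after elm

- target taken out counts as made
- additions bring no volume worth counting

**First round.** From 20.0 h to 72.0 h, the south-west readings show a consumed fraction of 70.1% on average, close to the ratio. The coupling partner therefore reads as the limiting reagent. If every consumed substrate became target, the flask would show 70.0%, but its target readings average 40.8%.

**Second round.** That reading goes back into the rule as the target share, the fraction of consumed substrate found as target, with 0.582 as its reading. At 50 °C and with the ratio below one, target is then the share times the ratio. At 3.0 d the flask stands near 40.8%. From 20.0 h to 72.0 h the south-west target readings move by 0.6 percentage points, about the scatter of 0.5 points and less than 2 points, so this reckoning expects elm to add less than 2 points.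

**The border.** Larch raises the ratio to 1.05, and this passes 1, where substrate becomes the limiting charge. The rule stops there, so the consumed fraction is capped at the whole charge and not 1.05. The flask after larch should reach 58.2%, given that the 40 h of waiting is longer than the 12.0 h at which the south-west substrate readings had levelled. The share was read at one temperature with target left in the flask, so this reckoning puts no number on cedar or maple.

**The forecast.** The forecast, which said “So I read the plateau as partner exhausted”, gave 40.8% at 3.0 d, 67% after larch (range 56% to 71%) and 41% after elm, and it chose larch.

**The result.** The flask gives 40.8%, then 58.2% after larch and 40.8% after elm. The best option is maple, adding 23 points against 17 points for larch and 15 points for cedar. Beside the target stands the isomer of the product, 29.2% at 72.0 h, and by this step alone, both ways together, the pair relaxes with a half-life of 1.52 min, short against 3.0 d.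

    substrate + coupling partner ⇌ intermediate (K = 2.51 M⁻¹, k = 0.561 M⁻¹ min⁻¹, Ea = 78.0 kJ mol⁻¹, ΔH = −35.0 kJ mol⁻¹)
    intermediate → target (k = 0.0169 min⁻¹, Ea = 96.0 kJ mol⁻¹)
    target ⇌ isomer of the product (K = 0.715, k = 0.190 min⁻¹, Ea = 103 kJ mol⁻¹, ΔH = −77.0 kJ mol⁻¹)
    (constants at 50 °C)

With 0.34 M of coupling partner the ratio is 0.425, so the share times the ratio reckons 24.7% of target, and that neighbouring flask holds 24.8% of target.

The numbers in the tables were generated by integration for an exercise; noise was put on by code.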